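**Plan** (target cyclobutane numbering: C1 bears the pentenyl unit, C2 the 3-oxobutyl chain, C3 is CMe2, C4 is CH2)

- Retrosynthesis cuts, in order: the linoleate ester C–O bond; the CH3–C(=O) bond (nitrile + MeLi), the C=CH2 bond (Wittig) and the C(=O)–CH2 bond to the hydroxypropyl unit (Weinreb amide + Grignard); then the carboxyl and nitrile carbons are re-joined as C2–C3 of a cyclohexanone (Beckmann fragmentation read backwards); last the cyclobutane bonds C4–C1 and C3–C2.
- Enabling feature: C1 carries an sp2 carbon at ketone oxidation level, so C1–C2 is the α,β-bond of an enone. That carbon, C1, C2 and the three oxobutyl carbons up to the ketone carbon form a latent six-membered ring (cyclohex-2-enone), and the C4–C3 edge (CH2–CMe2) is isobutene.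
- Forward: the cyclobutane is made first as a bicyclo[4.2.0]octan-2-one; the six-membered ring is then opened at C2–C3 (α-oximation, fragmentation) to acid and nitrile; the two chains are completed and the ester is made last.
- Stereochemistry: C2 (R) comes from the catalyst-controlled photocycloaddition. C1 (S, trans) comes from thermodynamic equilibration of the cyclobutyl ketone after ring opening, so both ring-fusion epimers converge. The Z,Z-diene comes with linoleic acid.

Key step: step 1

Assumption: the enantiomer of the oxazaborolidine is the one that exposes the enone face leading to the (6R) adduct; if the sense of induction proves opposite, the mirror-image catalyst (from the other prolinol enantiomer) is used.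

**Step 1**
Reactants: 1 cyclohex-2-en-1-one; 2 2-methylpropene (isobutene)
Product: 4 (1R,6R)-7,7-dimethylbicyclo[4.2.0]octan-2-one, via trans-fused ketone 3 (not isolated)
Conditions: 2 (excess), AlBr3-activated chiral diarylprolinol-derived B-aryl oxazaborolidine (50 mol %), CH2Cl2, −75 °C, hν (366 nm); then basic Al2O3, CH2Cl2, rt
Reagents that add atoms: none
Why: Coordination of the AlBr3-activated oxazaborolidine to the carbonyl oxygen of 1 shifts the ππ* absorption to longer wavelength, so that at 366 nm mainly the chiral complex is excited; after intersystem crossing its triplet adds to 2 to give a triplet 1,4-diradical that closes to the cyclobutane after spin inversion. The closest known reaction type is the chiral-Lewis-acid-catalysed enantioselective intermolecular enone–alkene [2+2] photocycloaddition of cyclic enones with simple alkenes. The four-membered ring is closed in a stepwise [2+2] mode (one intermolecular C–C bond, then 1,4-diradical recombination), while the six-membered ring acts as a template that prevents E/Z decay of the excited alkene. C6 (the former β-carbon) is set by the catalyst, whose aryl group shields one face of the bound enone; C1 (the former α-carbon) is not set by the photoreaction (cis and trans fusion both arise), is levelled to the cis-fused ketone on alumina and is re-set later by equilibration. The step needs head-to-tail regioselectivity (CMe2 on the β-carbon, CH2 on the α-carbon), which should follow the usual preference of cyclohexenone with 1,1-dialkylethylenes in which the unsubstituted alkene carbon bonds so that the tertiary radical forms; enantioselectivity requires that the free enone stays unexcited, which the long wavelength, low temperature and high catalyst loading should secure.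

**Step 2**
Reactants: 4 (1R,6R)-7,7-dimethylbicyclo[4.2.0]octan-2-one
Product: 5 (1R,6R)-3-(hydroxyimino)-7,7-dimethylbicyclo[4.2.0]octan-2-one
Conditions: KOtBu, isopentyl nitrite, t-BuOH/THF, 0 °C; then aq. HCl
Reagents that add atoms: isopentyl nitrite, CC(C)CCON=O
Why: Claisen-type C-nitrosation of the ketone enolate by an alkyl nitrite; only the C3 methylene can tautomerise to the oxime and be held as its stable potassium oximate, whereas the ring-fusion methine C1 is hindered and its enolate would be exocyclic to the cyclobutane, and the cis ring fusion is the thermodynamic one and is kept.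

**Step 3**
Reactants: 5 (1R,6R)-3-(hydroxyimino)-7,7-dimethylbicyclo[4.2.0]octan-2-one
Product: 7 (1R,2R)-2-(2-cyanoethyl)-3,3-dimethylcyclobutane-1-carboxylic acid, via O-tosyl oxime 6 (not isolated)
Conditions: TsCl, aq. NaOH, acetone, 0 °C → rt; then aq. HCl
Reagents that add atoms: sodium hydroxide, [Na+].[OH-]
Why: Beckmann fragmentation (second-order Beckmann reaction) of an α-oximino ketone; O-sulfonylation, addition of hydroxide to the ketone and fragmentation of the C2–C3 bond with loss of tosylate should open the six-membered ring to a carboxylate and a nitrile without touching C1 or C6.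

**Step 4**
Reactants: 7 (1R,2R)-2-(2-cyanoethyl)-3,3-dimethylcyclobutane-1-carboxylic acid
Product: 9 (1R,2R)-2-(2-cyanoethyl)-N-methoxy-N,3,3-trimethylcyclobutane-1-carboxamide, via acyl imidazole 8 (not isolated)
Conditions: CDI, CH2Cl2, rt; then MeNH(OMe)·HCl, rt
Reagents that add atoms: N,O-dimethylhydroxylamine hydrochloride, CNOC.Cl
Why: Weinreb amide formation through the acyl imidazole under near-neutral conditions, which should leave the nitrile and the α-stereocentre untouched.

**Step 5**
Reactants: 9 (1R,2R)-2-(2-cyanoethyl)-N-methoxy-N,3,3-trimethylcyclobutane-1-carboxamide; 10 3-chloropropan-1-ol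
Product: 13 3-[(1R,2S)-2-(4-hydroxybutanoyl)-4,4-dimethylcyclobutyl]propanenitrile, via dimagnesium reagent 11 (not isolated), via cis hydroxy ketone 12 (not isolated)
Conditions: 10, i-PrMgCl, THF, −20 °C, then Mg, reflux; add 9, THF, −20 → 0 °C; aq. NH4Cl; then NaOMe (cat.), MeOH, 40 °C
Reagents that add atoms: none
Why: Weinreb ketone synthesis, in which the O-metallated Grignard reagent adds once to the N-methoxy-N-methylamide (stable magnesium chelate) faster than to the nitrile at 0 °C; catalytic methoxide then equilibrates the cyclobutyl ketone through its enolate to the trans isomer, in which the acyl group avoids the neighbouring cyanoethyl chain, and this sets the second stereocentre (S) under thermodynamic control.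

**Step 6**
Reactants: 13 3-[(1R,2S)-2-(4-hydroxybutanoyl)-4,4-dimethylcyclobutyl]propanenitrile
Product: 14 3-[(1R,2S)-2-(5-hydroxypent-1-en-2-yl)-4,4-dimethylcyclobutyl]propanenitrile
Conditions: Ph3PCH3Br, KOtBu (3 equiv each), THF, 0 °C → rt
Reagents that add atoms: methyltriphenylphosphonium bromide, C[P+](c1ccccc1)(c1ccccc1)c1ccccc1.[Br-]
Why: Wittig methylenation of the hindered ketone with excess non-stabilised ylide (the alkoxide is carried along and the nitrile should be inert at this temperature); any base-induced equilibration at the α-carbon still favours the trans arrangement, which is fixed once the carbonyl is gone.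

**Step 7**
Reactants: 14 3-[(1R,2S)-2-(5-hydroxypent-1-en-2-yl)-4,4-dimethylcyclobutyl]propanenitrile
Product: 16 4-[(1R,2S)-2-(5-hydroxypent-1-en-2-yl)-4,4-dimethylcyclobutyl]butan-2-one, via ketimine 15 (not isolated)
Conditions: MeLi (3.5 equiv), Et2O, −78 → 0 °C; then cold aq. HCl
Reagents that add atoms: methyllithium, [Li]C; water, O
Why: Addition of an organolithium to a nitrile stops at the N-lithio ketimine, which is hydrolysed on mild acidic work-up to the methyl ketone; the first equivalent is consumed by the hydroxyl group and the isolated alkene is inert.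

**Step 8**
Reactants: 16 4-[(1R,2S)-2-(5-hydroxypent-1-en-2-yl)-4,4-dimethylcyclobutyl]butan-2-one; 17 (9Z,12Z)-octadeca-9,12-dienoic acid (linoleic acid)
Product: 18 4-[(1S,2R)-3,3-dimethyl-2-(3-oxobutyl)cyclobutyl]pent-4-en-1-yl (9Z,12Z)-octadeca-9,12-dienoate (IN0146)
Conditions: DCC, DMAP (cat.), CH2Cl2, 0 °C → rt
Reagents that add atoms: none
Why: Steglich esterification acylates the primary alcohol under neutral conditions that should not isomerise the skipped Z,Z-diene, enolise the ketone or touch the 1,1-disubstituted alkene.

**Compound list**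

1 | cyclohex-2-en-1-one | O=C1C=CCCC1 | starting material
2 | 2-methylpropene (isobutene) | C=C(C)C | starting material
3 | (1S,6R)-7,7-dimethylbicyclo[4.2.0]octan-2-one (trans-fused) | O=C1CCC[C@@H]2[C@@H]1CC2(C)C | intermediate
4 | (1R,6R)-7,7-dimethylbicyclo[4.2.0]octan-2-one (cis-fused) | O=C1CCC[C@@H]2[C@H]1CC2(C)C | intermediate
5 | (1R,6R)-3-(hydroxyimino)-7,7-dimethylbicyclo[4.2.0]octan-2-one | O=C1C(=NO)CC[C@@H]2[C@H]1CC2(C)C | intermediate
6 | (1R,6R)-7,7-dimethyl-3-{[(4-methylbenzenesulfonyl)oxy]imino}bicyclo[4.2.0]octan-2-one | O=C1C(=NOS(=O)(=O)c3ccc(C)cc3)CC[C@@H]2[C@H]1CC2(C)C | intermediate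
7 | (1R,2R)-2-(2-cyanoethyl)-3,3-dimethylcyclobutane-1-carboxylic acid | OC(=O)[C@@H]1CC(C)(C)[C@@H]1CCC#N | intermediate
8 | 3-[(1R,2R)-2-(1H-imidazole-1-carbonyl)-4,4-dimethylcyclobutyl]propanenitrile | O=C(n2ccnc2)[C@@H]1CC(C)(C)[C@@H]1CCC#N | intermediate
9 | (1R,2R)-2-(2-cyanoethyl)-N-methoxy-N,3,3-trimethylcyclobutane-1-carboxamide | CON(C)C(=O)[C@@H]1CC(C)(C)[C@@H]1CCC#N | intermediate
10 | 3-chloropropan-1-ol | OCCCCl | starting material
11 | chloromagnesium 3-(chloromagnesio)propan-1-olate | Cl[Mg]CCCO[Mg]Cl | intermediate
12 | 3-[(1R,2R)-2-(4-hydroxybutanoyl)-4,4-dimethylcyclobutyl]propanenitrile (cis) | OCCCC(=O)[C@@H]1CC(C)(C)[C@@H]1CCC#N | intermediate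
13 | 3-[(1R,2S)-2-(4-hydroxybutanoyl)-4,4-dimethylcyclobutyl]propanenitrile (trans) | OCCCC(=O)[C@H]1CC(C)(C)[C@@H]1CCC#N | intermediate
14 | 3-[(1R,2S)-2-(5-hydroxypent-1-en-2-yl)-4,4-dimethylcyclobutyl]propanenitrile | C=C(CCCO)[C@H]1CC(C)(C)[C@@H]1CCC#N | intermediate
15 | 4-[(1R,2S)-2-(5-hydroxypent-1-en-2-yl)-4,4-dimethylcyclobutyl]butan-2-imine | C=C(CCCO)[C@H]1CC(C)(C)[C@@H]1CCC(C)=N | intermediate
16 | 4-[(1R,2S)-2-(5-hydroxypent-1-en-2-yl)-4,4-dimethylcyclobutyl]butan-2-one | C=C(CCCO)[C@H]1CC(C)(C)[C@@H]1CCC(C)=O | intermediate
17 | (9Z,12Z)-octadeca-9,12-dienoic acid | CCCCC/C=C\C/C=C\CCCCCCCC(=O)O | starting material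
18 | 4-[(1S,2R)-3,3-dimethyl-2-(3-oxobutyl)cyclobutyl]pent-4-en-1-yl (9Z,12Z)-octadeca-9,12-dienoate | C=C(CCCOC(=O)CCCCCCC/C=C\C/C=C\CCCCC)[C@H]1CC(C)(C)[C@@H]1CCC(C)=O | target

**Totals**

Total step count: 8. Longest linear sequence: 8 steps (the Grignard reagent of step 5 is made in the same operation).

**Steps most likely to fail**

1. Step 1. The uncatalysed photoreaction of free enone may erode the enantioselectivity, the strong Lewis acid may start oligomerisation of isobutene, and some head-to-head addition may occur. Fallback (sets out from 1 and 2, comes back at 4): irradiation of 1 with 2 without the Lewis acid (λ = 350 nm, CH2Cl2, −70 °C) and passage over basic alumina should give the racemic cis-fused ketone, that is 4 and its enantiomer (1S,6S)-7,7-dimethylbicyclo[4.2.0]octan-2-one F2, the trans-fused primary adducts 3 and (1R,6S)-7,7-dimethylbicyclo[4.2.0]octan-2-one F1 being converted on the alumina. Ketalisation of the racemate with (1R,2R)-1,2-diphenylethane-1,2-diol (TsOH cat., benzene, Dean–Stark) should give the diastereomeric ketals (1R,4'R,5'R,6R)-7,7-dimethyl-4',5'-diphenylspiro[bicyclo[4.2.0]octane-2,2'-[1,3]dioxolane] F3 and (1S,4'R,5'R,6S)-7,7-dimethyl-4',5'-diphenylspiro[bicyclo[4.2.0]octane-2,2'-[1,3]dioxolane] F4, to be separated by chromatography or crystallisation. Hydrolysis of F3 (aq. HCl, THF) returns 4.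

2. Step 2. Nitrosation may take place at the ring-fusion methine, which would be followed by cleavage of the C1–C2 bond and loss of the bicyclic ketone. Fallback (sets out from 4, comes back at 5): regiocontrol through a temporary activating group. Claisen formylation of 4 (NaH, ethyl formate, THF) can only give the stable enolised product at the methylene, (1R,6R)-3-(hydroxymethylidene)-7,7-dimethylbicyclo[4.2.0]octan-2-one F5. Nitrosative deformylation of F5 (NaNO2, aq. AcOH, 0 °C) should then give 5 with loss of the formyl group.

3. Step 7. Methyllithium may deprotonate the nitrile at its α-carbon instead of adding, so that conversion stays incomplete. Fallback (sets out from 14, comes back at 16): hydrolysis of the nitrile (KOH, ethylene glycol/H2O, 130 °C) should give 3-[(1R,2S)-2-(5-hydroxypent-1-en-2-yl)-4,4-dimethylcyclobutyl]propanoic acid F6. Treating F6 with excess MeLi (THF, 0 °C, inverse quench into cold aq. acid) is the classical conversion of a lithium carboxylate into a methyl ketone and should return 16.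

**Further compounds**

F1 | step 1 | (1R,6S)-7,7-dimethylbicyclo[4.2.0]octan-2-one | O=C1CCC[C@H]2[C@H]1CC2(C)C
F2 | step 1 | (1S,6S)-7,7-dimethylbicyclo[4.2.0]octan-2-one | O=C1CCC[C@H]2[C@@H]1CC2(C)C
F3 | step 1 | (1R,4'R,5'R,6R)-7,7-dimethyl-4',5'-diphenylspiro[bicyclo[4.2.0]octane-2,2'-[1,3]dioxolane] | C13(O[C@H](c4ccccc4)[C@@H](c4ccccc4)O3)CCC[C@@H]2[C@H]1CC2(C)C
F4 | step 1 | (1S,4'R,5'R,6S)-7,7-dimethyl-4',5'-diphenylspiro[bicyclo[4.2.0]octane-2,2'-[1,3]dioxolane] | C13(O[C@H](c4ccccc4)[C@@H](c4ccccc4)O3)CCC[C@H]2[C@@H]1CC2(C)C
F5 | step 2 | (1R,6R)-3-(hydroxymethylidene)-7,7-dimethylbicyclo[4.2.0]octan-2-one | O=C1C(=CO)CC[C@@H]2[C@H]1CC2(C)C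
F6 | step 7 | 3-[(1R,2S)-2-(5-hydroxypent-1-en-2-yl)-4,4-dimethylcyclobutyl]propanoic acid | C=C(CCCO)[C@H]1CC(C)(C)[C@@H]1CCC(=O)O
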